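The 2,2-dimethyl-2H-pyran ring fused at C7–O/C8 of the flavone (O, CMe2, CH=CH and the two arene carbons) is traced back to the furan ring of a benzofuran. In the key step lithium with catalytic DTBB cleaves the furan O–C2 bond of 6-methoxy-4-(methoxymethoxy)benzofuran, the cis-vinyllithium phenoxide adds to acetone and mild acid closes the diol, so the five-membered ring takes up the acetone carbon between O and CH and becomes the six-membered pyran. It exploits the cis CH=CH unit and the aryl–O bond of the pyran ring, both already present in the furan. Ortho-metalation, Stille prenylation, Claisen condensation, chromone closure and a copper-catalysed O-vinylation then build the flavone and the oxepine.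

Key step: step 4

Assumption: the target has no stereocentre, so the only geometric element to control is the Z alkene of the pyran ring; 4,6-dihydroxybenzofuran-3(2H)-one, methyl 2-hydroxy-4,5-dimethoxybenzoate and 3-methylbuta-1,2-diene are taken as purchasable.

Step 1
Reactants: 1 4,6-dihydroxybenzofuran-3(2H)-one
Product: 2 4-hydroxy-6-methoxybenzofuran-3(2H)-one
Conditions: Me2SO4 (1.05 equiv), K2CO3 (1.1 equiv), acetone, reflux
Reagents that add atoms: dimethyl sulfate, COS(=O)(=O)OC
Why: The 4-OH is held in a hydrogen bond to the C3 carbonyl whereas the 6-OH, para to the acyl-bearing carbon, is the free and more acidic phenol, so a Williamson O-methylation with one equivalent of reagent should occur at O6 only.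

Step 2
Reactants: 2 4-hydroxy-6-methoxybenzofuran-3(2H)-one
Product: 4 6-methoxybenzofuran-4-ol, via dihydrobenzofurandiol 3 (not isolated)
Conditions: NaBH4 (3 equiv), EtOH, 0 °C to rt; then 2 M HCl, rt
Reagents that add atoms: none
Why: Borohydride reduction of the coumaranone carbonyl gives the benzylic alcohol, which under acid should lose water through the oxygen-stabilised benzylic cation and the C2 proton to give the aromatic benzofuran (reduction then E1 dehydration; the transient carbinol stereocentre is racemic and is destroyed).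

Step 3
Reactants: 4 6-methoxybenzofuran-4-ol
Product: 5 6-methoxy-4-(methoxymethoxy)benzofuran
Conditions: NaH (1.1 equiv), MOMCl (1.1 equiv), THF/DMF, 0 °C to rt
Reagents that add atoms: chloromethyl methyl ether, COCCl
Why: Williamson etherification of the sodium phenoxide installs a MOM ether that keeps the substrate neutral for the reductive lithiation, later directs the ortho-lithiation and is removed by mild acid.

Step 4
Reactants: 5 6-methoxy-4-(methoxymethoxy)benzofuran
Product: 8 7-methoxy-5-(methoxymethoxy)-2,2-dimethyl-2H-chromene, via vinyllithium phenoxide 6 (not isolated), via allylic diol 7 (not isolated)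
Conditions: Li powder (excess), DTBB (5 mol%), THF, 0 °C; acetone, −78 °C; H2O; then PPTS (cat.), CH2Cl2, rt
Reagents that add atoms: acetone, CC(C)=O
Why: Two single-electron transfers from lithium, shuttled by the DTBB radical anion, populate the styrene-type π* of the furan and break its vinylic O–C2 bond, giving the phenoxide and a configurationally stable cis-vinyllithium 6 that adds 1,2 to acetone; the Z-diol 7 then ionises under mild acid at the tertiary allylic carbon and the phenol oxygen closes the ring, so that the furan ring (O, C2, C3, C3a, C7a) has gained the acetone carbon between O and C2 and is now the 2,2-dimethyl-2H-pyran. The closest known reaction type is the arene-catalysed reductive lithiation (ring opening) of benzofuran with carbonyl trapping and cyclodehydration of the diol to a 2H-chromene. The ring closure is a 6-endo attack of oxygen on the tertiary end of the Z-allyl cation, equivalent to an oxa-6π electrocyclisation of the ortho-quinone methide form. No stereocentre is formed and the Z geometry needed for closure is inherited from the ring. The step needs cleavage of the vinylic C–O bond in preference to the ArO–CH3 and ArO–CH2OCH3 bonds, which the easier reduction of the conjugated furan and a short reaction at 0 °C should secure, and it needs addition rather than enolisation of acetone, favoured at −78 °C. The site of fusion (oxygen on the future C7, carbon on the future C8) cannot scramble because the aryl–O bond is never broken.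

Step 5
Reactants: 8 7-methoxy-5-(methoxymethoxy)-2,2-dimethyl-2H-chromene
Product: 11 1-(5-hydroxy-7-methoxy-2,2-dimethyl-2H-chromen-6-yl)ethanone, via aryllithium 9 (not isolated), via MOM ketone 10 (not isolated)
Conditions: n-BuLi (1.2 equiv), THF, 0 °C; MeC(O)N(OMe)Me, −78 °C to 0 °C; then 2 M HCl/MeOH, rt
Reagents that add atoms: N-methoxy-N-methylacetamide, CC(=O)N(C)OC
Why: Directed ortho-metalation should occur at C6, where the chelating MOM oxygen and the methoxy oxygen cooperate (C8 has only the weaker methoxy/ring-oxygen pair), the aryllithium is acylated by the N-methoxy-N-methylamide through a stable tetrahedral chelate that prevents over-addition, and the MOM ether ortho to the new ketone is cleaved by dilute acid.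

Step 6
Reactants: 11 1-(5-hydroxy-7-methoxy-2,2-dimethyl-2H-chromen-6-yl)ethanone
Product: 12 1-(5-hydroxy-8-iodo-7-methoxy-2,2-dimethyl-2H-chromen-6-yl)ethanone
Conditions: NIS (1.05 equiv), MeCN, 0 °C to rt
Reagents that add atoms: N-iodosuccinimide, O=C1CCC(=O)N1I
Why: C8 is the only free arene position and lies ortho to the methoxy and ring oxygens and para to the phenol, so electrophilic aromatic iodination should take place there.

Step 7
Reactants: 12 1-(5-hydroxy-8-iodo-7-methoxy-2,2-dimethyl-2H-chromen-6-yl)ethanone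
Product: 13 1-[5-hydroxy-7-methoxy-2,2-dimethyl-8-(3-methylbut-2-enyl)-2H-chromen-6-yl]ethanone
Conditions: Pd(PPh3)4 (5 mol%), tributyl(3-methylbut-2-en-1-yl)stannane (1.5 equiv), DMF, 95 °C
Reagents that add atoms: tributyl(3-methylbut-2-en-1-yl)stannane, CCCC[Sn](CCCC)(CCCC)CC=C(C)C
Why: Stille coupling (oxidative addition of the aryl iodide to zerovalent palladium, transmetalation of the allylstannane at its CH2 terminus, reductive elimination) should give the linear C-prenyl arene and tolerates the hydrogen-bonded phenol and the ketone.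

Step 8
Reactants: 14 methyl 2-hydroxy-4,5-dimethoxybenzoate
Product: 15 methyl 4,5-dimethoxy-2-(methoxymethoxy)benzoate
Conditions: NaH (1.2 equiv), MOMCl (1.2 equiv), DMF, 0 °C to rt
Reagents that add atoms: chloromethyl methyl ether, COCCl
Why: Williamson etherification masks the B-ring oxygen so that later only the A-ring phenol can close the chromone.

Step 9
Reactants: 13 1-[5-hydroxy-7-methoxy-2,2-dimethyl-8-(3-methylbut-2-enyl)-2H-chromen-6-yl]ethanone, 15 methyl 4,5-dimethoxy-2-(methoxymethoxy)benzoate
Product: 16 1-[4,5-dimethoxy-2-(methoxymethoxy)phenyl]-3-[5-hydroxy-7-methoxy-2,2-dimethyl-8-(3-methylbut-2-enyl)-2H-chromen-6-yl]propane-1,3-dione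
Conditions: LiN(SiMe3)2 (3.5 equiv), THF, −78 °C to 50 °C; then 1 M HCl, 0 °C
Reagents that add atoms: none
Why: Crossed Claisen condensation: the methyl ketone enolate of the phenoxide–enolate dianion adds to the non-enolisable benzoate and the equilibrium is drawn forward by formation of the stabilised diketonate.

Step 10
Reactants: 17 3-methylbuta-1,2-diene
Product: 19 1,2-dibromo-3-methylbut-2-ene, via 2,3-dibromo-3-methylbut-1-ene 18 (not isolated)
Conditions: Br2 (1.0 equiv), CH2Cl2, −78 °C; then rt until the allylic isomers have equilibrated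
Reagents that add atoms: bromine, BrBr
Why: Electrophilic addition of one equivalent of bromine to the allene gives the tertiary allylic dibromide, which should equilibrate by 1,3-bromide shift to the primary allylic bromide carrying the tetrasubstituted bromoalkene (either isomer alkylates a soft carbanion at the CH2 terminus to the same product).

Step 11
Reactants: 16 1-[4,5-dimethoxy-2-(methoxymethoxy)phenyl]-3-[5-hydroxy-7-methoxy-2,2-dimethyl-8-(3-methylbut-2-enyl)-2H-chromen-6-yl]propane-1,3-dione, 19 1,2-dibromo-3-methylbut-2-ene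
Product: 20 2-(2-bromo-3-methylbut-2-enyl)-1-[4,5-dimethoxy-2-(methoxymethoxy)phenyl]-3-[5-hydroxy-7-methoxy-2,2-dimethyl-8-(3-methylbut-2-enyl)-2H-chromen-6-yl]propane-1,3-dione (racemic)
Conditions: K2CO3 (1.5 equiv), 19 (1.1 equiv), acetone, rt
Reagents that add atoms: none
Why: SN2 C-alkylation of the doubly activated methylene by the allylic bromide under mild carbonate conditions, the vinylic bromide being inert and the hydrogen-bonded phenol the weaker nucleophile; the new stereocentre is racemic and disappears in step 12.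

Step 12
Reactants: 20 2-(2-bromo-3-methylbut-2-enyl)-1-[4,5-dimethoxy-2-(methoxymethoxy)phenyl]-3-[5-hydroxy-7-methoxy-2,2-dimethyl-8-(3-methylbut-2-enyl)-2H-chromen-6-yl]propane-1,3-dione
Product: 22 3-(2-bromo-3-methylbut-2-enyl)-2-(2-hydroxy-4,5-dimethoxyphenyl)-5-methoxy-8,8-dimethyl-6-(3-methylbut-2-enyl)-4H,8H-pyrano[2,3-h]chromen-4-one, via MOM flavone 21 (not isolated)
Conditions: NaOAc, AcOH, 100 °C; then MeOH, 3 M HCl, 50 °C
Reagents that add atoms: none
Why: In buffered acetic acid only the A-ring phenol is free, so hemiketal formation on the B-ring ketone and loss of water (cyclodehydration to the 4H-chromen-4-one) fix the flavone regiochemistry before the MOM acetal is cleaved by the added HCl in methanol; the bromoalkene, prenyl and chromene alkenes have no neighbouring free hydroxyl and should survive.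

Step 13
Reactants: 22 3-(2-bromo-3-methylbut-2-enyl)-2-(2-hydroxy-4,5-dimethoxyphenyl)-5-methoxy-8,8-dimethyl-6-(3-methylbut-2-enyl)-4H,8H-pyrano[2,3-h]chromen-4-one
Product: 23 CNP0192589.0
Conditions: CuI (10 mol%), 1,10-phenanthroline (20 mol%), Cs2CO3 (2 equiv), toluene, 110 °C
Reagents that add atoms: none
Why: Ullmann-type intramolecular C–O coupling of the caesium phenoxide with the vinylic C–Br bond on monovalent copper should close the seven-membered enol ether, with the position of the C=C(CH3)2 bond fixed by the bromoalkene so that no alkene isomer can arise.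

Compound list
1 | 4,6-dihydroxybenzofuran-3(2H)-one | O=C1COc2cc(O)cc(O)c12 | starting material
2 | 4-hydroxy-6-methoxybenzofuran-3(2H)-one | O=C1COc2cc(OC)cc(O)c12 | intermediate
3 | 6-methoxy-2,3-dihydrobenzofuran-3,4-diol (racemic) | OC1COc2cc(OC)cc(O)c12 | intermediate
4 | 6-methoxybenzofuran-4-ol | COc1cc(O)c2ccoc2c1 | intermediate
5 | 6-methoxy-4-(methoxymethoxy)benzofuran | COCOc1cc(OC)cc2occc12 | intermediate
6 | lithium 2-[(Z)-2-lithioethenyl]-5-methoxy-3-(methoxymethoxy)phenolate | [Li]/C=C\c1c(O[Li])cc(OC)cc1OCOC | intermediate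
7 | 2-[(Z)-3-hydroxy-3-methylbut-1-enyl]-5-methoxy-3-(methoxymethoxy)phenol | CC(C)(O)/C=C\c1c(O)cc(OC)cc1OCOC | intermediate
8 | 7-methoxy-5-(methoxymethoxy)-2,2-dimethyl-2H-chromene | COCOc1cc(OC)cc2OC(C)(C)C=Cc12 | intermediate
9 | [7-methoxy-5-(methoxymethoxy)-2,2-dimethyl-2H-chromen-6-yl]lithium | [Li]c1c(OC)cc2OC(C)(C)C=Cc2c1OCOC | intermediate
10 | 1-[7-methoxy-5-(methoxymethoxy)-2,2-dimethyl-2H-chromen-6-yl]ethanone | CC(=O)c1c(OC)cc2OC(C)(C)C=Cc2c1OCOC | intermediate
11 | 1-(5-hydroxy-7-methoxy-2,2-dimethyl-2H-chromen-6-yl)ethanone | CC(=O)c1c(OC)cc2OC(C)(C)C=Cc2c1O | intermediate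
12 | 1-(5-hydroxy-8-iodo-7-methoxy-2,2-dimethyl-2H-chromen-6-yl)ethanone | CC(=O)c1c(OC)c(I)c2OC(C)(C)C=Cc2c1O | intermediate
13 | 1-[5-hydroxy-7-methoxy-2,2-dimethyl-8-(3-methylbut-2-enyl)-2H-chromen-6-yl]ethanone | CC(=O)c1c(OC)c(CC=C(C)C)c2OC(C)(C)C=Cc2c1O | intermediate
14 | methyl 2-hydroxy-4,5-dimethoxybenzoate | COC(=O)c1cc(OC)c(OC)cc1O | starting material
15 | methyl 4,5-dimethoxy-2-(methoxymethoxy)benzoate | COCOc1cc(OC)c(OC)cc1C(=O)OC | intermediate
16 | 1-[4,5-dimethoxy-2-(methoxymethoxy)phenyl]-3-[5-hydroxy-7-methoxy-2,2-dimethyl-8-(3-methylbut-2-enyl)-2H-chromen-6-yl]propane-1,3-dione | COCOc1cc(OC)c(OC)cc1C(=O)CC(=O)c1c(OC)c(CC=C(C)C)c2OC(C)(C)C=Cc2c1O | intermediate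
17 | 3-methylbuta-1,2-diene | CC(C)=C=C | starting material
18 | 2,3-dibromo-3-methylbut-1-ene | CC(C)(Br)C(Br)=C | intermediate
19 | 1,2-dibromo-3-methylbut-2-ene | CC(C)=C(Br)CBr | intermediate
20 | 2-(2-bromo-3-methylbut-2-enyl)-1-[4,5-dimethoxy-2-(methoxymethoxy)phenyl]-3-[5-hydroxy-7-methoxy-2,2-dimethyl-8-(3-methylbut-2-enyl)-2H-chromen-6-yl]propane-1,3-dione (racemic) | COCOc1cc(OC)c(OC)cc1C(=O)C(CC(Br)=C(C)C)C(=O)c1c(OC)c(CC=C(C)C)c2OC(C)(C)C=Cc2c1O | intermediate
21 | 3-(2-bromo-3-methylbut-2-enyl)-2-[4,5-dimethoxy-2-(methoxymethoxy)phenyl]-5-methoxy-8,8-dimethyl-6-(3-methylbut-2-enyl)-4H,8H-pyrano[2,3-h]chromen-4-one | COCOc1cc(OC)c(OC)cc1-c1oc2c3C=CC(C)(C)Oc3c(CC=C(C)C)c(OC)c2c(=O)c1CC(Br)=C(C)C | intermediate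
22 | 3-(2-bromo-3-methylbut-2-enyl)-2-(2-hydroxy-4,5-dimethoxyphenyl)-5-methoxy-8,8-dimethyl-6-(3-methylbut-2-enyl)-4H,8H-pyrano[2,3-h]chromen-4-one | COc1cc(O)c(cc1OC)-c1oc2c3C=CC(C)(C)Oc3c(CC=C(C)C)c(OC)c2c(=O)c1CC(Br)=C(C)C | intermediate
23 | CNP0192589.0: 5-methoxy-6-prenyl flavone with a 2,2-dimethyl-2H-pyran ring fused at C7–O/C8, a 4′,5′-dimethoxy B ring, and a seven-membered oxepine formed by the bridge C3–CH2–C(=C(CH3)2)–O–C2′ | COc1cc2c(cc1OC)-c1oc3c4c(c(CC=C(C)C)c(OC)c3c(=O)c1CC(=C(C)C)O2)OC(C)(C)C=C4 | target

Total step count: 13. Longest linear sequence: 11 steps (steps 1, 2, 3, 4, 5, 6, 7, 9, 11, 12, 13).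

Steps most likely to fail

Step 4. The electron-rich, doubly alkoxylated benzofuran may accept electrons too slowly, or electron transfer may run on into cleavage of the aryl–OCH3 or aryl–OCH2OCH3 bonds, or the vinyllithium may be protonated before it meets acetone. The fallback sets out from 5 and returns at 8. A nickel-catalysed ring-opening Kumada coupling of the furan C2–O bond with isopropenylmagnesium bromide (Ni(cod)2, PCy3, toluene, 80 °C; oxidative addition of the vinylic C–O bond to zerovalent nickel with retention of the cis geometry) should give 2-[(Z)-3-methylbuta-1,3-dienyl]-5-methoxy-3-(methoxymethoxy)phenol F1. PPTS then protonates the terminal CH2 of the diene to the same Z-allyl cation as in step 4 and the phenol oxygen closes the pyran ring to 8. The ring still grows from five to six members, now by taking up the isopropenyl carbon.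

Step 13. Oxidative addition of the tetrasubstituted bromoalkene to monovalent copper may be too slow for the seven-membered closure, so that protodebromination or base-induced loss of HBr toward the allene takes over. The fallback sets out from 16 and returns at 23. C-alkylation of 16 with 1-bromo-3-methylbutan-2-one (K2CO3, acetone, rt) should give 1-[4,5-dimethoxy-2-(methoxymethoxy)phenyl]-3-[5-hydroxy-7-methoxy-2,2-dimethyl-8-(3-methylbut-2-enyl)-2H-chromen-6-yl]-2-(3-methyl-2-oxobutyl)propane-1,3-dione F2. Treatment as in step 12 (NaOAc/AcOH, then HCl/MeOH) should give 2-(2-hydroxy-4,5-dimethoxyphenyl)-5-methoxy-8,8-dimethyl-3-(3-methyl-2-oxobutyl)-6-(3-methylbut-2-enyl)-4H,8H-pyrano[2,3-h]chromen-4-one F3. TsOH (cat.) in toluene with azeotropic removal of water should then form the seven-membered hemiketal between the 2′-OH and the side-chain ketone and dehydrate it toward the isopropyl carbon, giving the tetrasubstituted enol ether 23.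

Step 5. Lithiation may take place in part at C8, between the methoxy and ring oxygens, or n-BuLi may add across the chromene double bond. The fallback sets out from 8 and returns at 11. Cleavage of the MOM ether (PPTS, MeOH, 50 °C) should give 7-methoxy-2,2-dimethyl-2H-chromen-5-ol F4. Magnesium-mediated ortho-formylation (MgCl2, Et3N, paraformaldehyde, MeCN, reflux) can only reach C6, the sole position ortho to the phenol, and should give 5-hydroxy-7-methoxy-2,2-dimethyl-2H-chromene-6-carbaldehyde F5. MeMgBr (excess, THF, 0 °C) should give racemic 6-(1-hydroxyethyl)-7-methoxy-2,2-dimethyl-2H-chromen-5-ol F6, and MnO2 (CH2Cl2, rt) should oxidise the benzylic alcohol to 11.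

Further compounds
F1 | step 4 | 2-[(Z)-3-methylbuta-1,3-dienyl]-5-methoxy-3-(methoxymethoxy)phenol | CC(=C)/C=C\c1c(O)cc(OC)cc1OCOC
F2 | step 13 | 1-[4,5-dimethoxy-2-(methoxymethoxy)phenyl]-3-[5-hydroxy-7-methoxy-2,2-dimethyl-8-(3-methylbut-2-enyl)-2H-chromen-6-yl]-2-(3-methyl-2-oxobutyl)propane-1,3-dione (racemic) | COCOc1cc(OC)c(OC)cc1C(=O)C(CC(=O)C(C)C)C(=O)c1c(OC)c(CC=C(C)C)c2OC(C)(C)C=Cc2c1O
F3 | step 13 | 2-(2-hydroxy-4,5-dimethoxyphenyl)-5-methoxy-8,8-dimethyl-3-(3-methyl-2-oxobutyl)-6-(3-methylbut-2-enyl)-4H,8H-pyrano[2,3-h]chromen-4-one | COc1cc(O)c(cc1OC)-c1oc2c3C=CC(C)(C)Oc3c(CC=C(C)C)c(OC)c2c(=O)c1CC(=O)C(C)C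
F4 | step 5 | 7-methoxy-2,2-dimethyl-2H-chromen-5-ol | COc1cc(O)c2C=CC(C)(C)Oc2c1
F5 | step 5 | 5-hydroxy-7-methoxy-2,2-dimethyl-2H-chromene-6-carbaldehyde | COc1cc2OC(C)(C)C=Cc2c(O)c1C=O
F6 | step 5 | 6-(1-hydroxyethyl)-7-methoxy-2,2-dimethyl-2H-chromen-5-ol (racemic) | COc1cc2OC(C)(C)C=Cc2c(O)c1C(C)O
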